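**Plan** (atoms carry labdane numbers C1–C20)

- Retrosynthesis: the (12Z)-diene is cut at C13–C14 (Stille coupling) and C12=C13 (iodo-Wittig) back to a C9 vinyl group. The C6/C7 oxygens and H5 are traced to a ring B Δ5-7-ketone, and ring B is then cut at C5–C6 and C8–C9 in one stroke.
- Forward: ring A is 2,2,6-trimethylcyclohexanone. C10 is made quaternary by asymmetric allylation, and the allyl group (C9, C11, C12) is turned into an (E)-allyl ether of acetoin (C6, C7, C8, C17).
- Enabling feature: the C8 carbinol oxygen lies 1,4 to C12 across C9–C11, so an O–C12 ether is a cleavable tether through which a [3,3] shift hands C8 to C9. C5 is a non-enolisable ketone between quaternary C4 and C10, so it can only be the acceptor for the C6 methyl ketone that the shift unveils, and ring B (C5–C10) closes in the same pot.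
- Stereochemistry: C10 from the chiral palladium catalyst; C8 and C9 from the chair [3,3] transition state; H5 from dissolving-metal protonation; C6 (Rubottom) and C7 (axial hydride) from attack opposite the axial C10 and C8 methyl groups; 12Z from the iodo-ylide olefination and a stereoretentive coupling.

Key step: step 6

Remark: racemic acetoin suffices because its stereocentre becomes sp2 in step 6; "cis/trans" below always refers to the C10 methyl group on ring B.

Step 1
Reactants: 1 2,2,6-trimethylcyclohexan-1-one; 2 allyl chloroformate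
Product: 4 allyl 2,6,6-trimethylcyclohex-1-en-1-yl carbonate, via lithium enolate 3 (not isolated)
Conditions: LiN(SiMe3)2, TMEDA, THF, −78 → 0 °C; then 2
Reagents that add atoms: none
Why: the ketone can enolise only toward the methyl-bearing carbon (future C10), and the hindered tetrasubstituted lithium enolate is acylated on oxygen by the chloroformate (enol carbonate formation).

Step 2
Reactants: 4 allyl 2,6,6-trimethylcyclohex-1-en-1-yl carbonate
Product: 5 (S)-2-allyl-2,6,6-trimethylcyclohexan-1-one
Conditions: Pd2(dba)3 (tris(dibenzylideneacetone)dipalladium, zerovalent palladium, cat.), (S)-t-Bu-PHOX (cat.), THF, 25 °C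
Reagents that add atoms: none
Why: decarboxylative asymmetric allylic alkylation (Tsuji allylation) through a chiral phosphinooxazoline–palladium enolate sets the quaternary C10 centre; the ligand enantiomer is chosen for the S ketone, which (S)-t-Bu-PHOX should give by analogy with simpler 2-methylcyclohexanone enol carbonates.

Step 3
Reactants: 5 (S)-2-allyl-2,6,6-trimethylcyclohexan-1-one
Product: 6 (S)-2,2,6-trimethyl-6-[(E)-prop-1-en-1-yl]cyclohexan-1-one
Conditions: PdCl2(MeCN)2 (divalent palladium, cat.), toluene, 60 °C
Reagents that add atoms: none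
Why: transition-metal-catalysed olefin isomerisation moves the terminal alkene into the more stable (E)-disubstituted position; C10 has no α-hydrogen and cannot epimerise.

Step 4
Reactants: 6 (S)-2,2,6-trimethyl-6-[(E)-prop-1-en-1-yl]cyclohexan-1-one
Product: 7 (S)-2-[(E)-3-bromoprop-1-en-1-yl]-2,6,6-trimethylcyclohexan-1-one
Conditions: N-bromosuccinimide, AIBN (cat.), PhCF3, 80 °C
Reagents that add atoms: N-bromosuccinimide O=C1CCC(=O)N1Br
Why: Wohl–Ziegler allylic bromination; the only allylic C–H bonds are those of the C12 methyl group, and the allyl radical should be brominated at the unhindered primary terminus, not at neopentyl C9, keeping the (E)-alkene.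

Step 5
Reactants: 7 (S)-2-[(E)-3-bromoprop-1-en-1-yl]-2,6,6-trimethylcyclohexan-1-one; 8 acetoin (3-hydroxybutan-2-one)
Product: 9 3-{[(2E)-3-[(1S)-1,3,3-trimethyl-2-oxocyclohexyl]prop-2-en-1-yl]oxy}butan-2-one
Conditions: 8 (excess), Ag2O, 4 Å molecular sieves, CH2Cl2, 25 °C, dark
Reagents that add atoms: none
Why: silver-oxide-assisted Williamson-type etherification of the α-hydroxy ketone with the primary allylic bromide under non-basic conditions that spare acetoin from aldol self-condensation; attack at the primary terminus is favoured over neopentyl C9.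

Step 6
Reactants: 9 3-{[(2E)-3-[(1S)-1,3,3-trimethyl-2-oxocyclohexyl]prop-2-en-1-yl]oxy}butan-2-one
Product: 12 ring B enone (8-hydroxy-8-methyl-9-vinyl Δ5-7-ketone), via ketol alkoxide 10 (not isolated), via aldol adduct 11 (not isolated)
Conditions: KOt-Bu (3 equiv), t-BuOH/THF 1:4, 0.02 M, 25 → 65 °C
Reagents that add atoms: none
Why: KOt-Bu equilibrates the ketone enolates of 9, and only the chelated tetrasubstituted potassium enolate (O– cis to the allyloxy oxygen) can react, by a chair [3,3] shift (anionic oxy-Claisen rearrangement of an α-allyloxy ketone enolate) that joins the former carbonyl carbon (C8) to C9, breaks the temporary O–C12 ether bond, turns the ether carbon into the C7 ketone and leaves C11=C12 as a vinyl group; a [2,3] shift of the same enolate would give the same constitution. The resulting alkoxide 10 carries a methyl ketone whose only enolisable carbon is C6, and its enolate closes ring B on the C5 ketone by a 6-(enolexo)-exo-trig aldol addition to 11, which loses hydroxide (E1cB) to the conjugated, non-enolisable enone 12, an intramolecular aldol condensation of the Robinson-annulation type. C8 and C9 are set together in the chair transition state, where the (E)-alkene places C10 equatorial and the chelated enolate places the C8 methyl equatorial and O– axial, which should give 8-OH trans to the 9-vinyl group and the 8-methyl cis to the 10-methyl. The alkene face is chosen by the C10 centre (acyl carbon C5 anti to the forming bond, ring CH2 inside, methyl outside). The step needs regioselective enolisation, secured by equilibration with only one productive enolate, and ring closure on a carbonyl flanked by two quaternary carbons, helped by intramolecularity, by the lack of any enolisable position at C5 and by the irreversible dehydration. High dilution suppresses intermolecular aldol reactions.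

Step 7
Reactants: 12 ring B enone
Product: 14 trans-fused bis(triethylsilyl) compound (C6=C7 silyl enol ether; C8 silyl ether), via dilithium enolate alkoxide 13 (not isolated)
Conditions: Li, NH3(l), THF, −78 °C; isoprene; NH3 removed; then Et3SiOTf, Et3N, THF, −78 → 0 °C
Reagents that add atoms: triethylsilyl trifluoromethanesulfonate CC[Si](CC)(CC)OS(=O)(=O)C(F)(F)F
Why: dissolving-metal conjugate reduction of the enone with stereoelectronically controlled axial protonation at C5 should give the trans ring fusion, and the regiodefined C6=C7 enolate is trapped on oxygen together with the C8 alkoxide (reductive silylation).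

Step 8
Reactants: 14 trans-fused bis(triethylsilyl) compound
Product: 16 6-(triethylsilyloxy)-7-ketone (C6–O trans; equatorial), via silyloxy epoxide 15 (not isolated)
Conditions: mCPBA (1.05 equiv), NaHCO3, CH2Cl2, −20 → 0 °C
Reagents that add atoms: 3-chloroperoxybenzoic acid O=C(OO)c1cccc(Cl)c1
Why: Rubottom oxidation; the electron-rich silyl enol ether is epoxidised far faster than the vinyl group, from the face opposite the axial C10 and C8 methyl groups, and the epoxide opens with 1,4-silyl shift to the C6 silyloxy ketone.

Step 9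
Reactants: 16 6-(triethylsilyloxy)-7-ketone
Product: 17 7-alcohol (C7–OH cis; equatorial)
Conditions: LiAlH4, Et2O, −78 °C
Reagents that add atoms: none
Why: the small hydride adds along the axial trajectory on the face away from the axial C8 methyl group (the equatorial approach is flanked by two silyloxy groups), which should give the equatorial C7 alcohol trans to both oxygen neighbours.

Step 10
Reactants: 17 7-alcohol
Product: 18 7-acetate
Conditions: Ac2O, DMAP, pyridine, 40 °C
Reagents that add atoms: acetic anhydride CC(=O)OC(C)=O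
Why: DMAP-catalysed acylation of the only free hydroxyl group places the acetate unambiguously on C7.

Step 11
Reactants: 18 7-acetate
Product: 20 primary alcohol (C12–OH), via alkylborane 19 (not isolated)
Conditions: 9-BBN, THF, 0 → 40 °C; then H2O2, pH 7 phosphate buffer, 0 → 25 °C
Reagents that add atoms: hydrogen peroxide OO
Why: anti-Markovnikov hydroboration of the monosubstituted alkene with a bulky dialkylborane that is inert to the acetate and silyl ethers, followed by buffered oxidation that keeps the acetate in place.

Step 12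
Reactants: 20 primary alcohol
Product: 21 C12 aldehyde
Conditions: Dess–Martin periodinane, NaHCO3, CH2Cl2, 0 → 25 °C
Reagents that add atoms: none
Why: Dess–Martin oxidation takes the primary alcohol to the aldehyde under buffered conditions; no other free hydroxyl group is present.

Step 13
Reactants: 21 C12 aldehyde; 22 ethyltriphenylphosphonium iodide
Product: 23 (12Z)-13-iodo alkene
Conditions: 22, n-BuLi, THF, 25 °C; I2, −78 °C; NaN(SiMe3)2, −78 → −20 °C; then 21, −78 °C
Reagents that add atoms: iodine II
Why: Wittig reaction with the α-iodo ylide made in the flask (Stork–Zhao-type iodo-olefination), a reaction type that gives (Z)-2-iodo-2-alkenes from aldehydes; at −78 °C the aldehyde should react without loss of the acetate.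

Step 14
Reactants: 23 (12Z)-13-iodo alkene; 24 tributyl(vinyl)stannane
Product: 25 6,8-bis-O-triethylsilyl ether of the target
Conditions: Pd2(dba)3 (zerovalent palladium, cat.), AsPh3, CuI, NMP, 25 → 40 °C
Reagents that add atoms: none
Why: Stille coupling proceeds with retention of alkene geometry, so the (Z)-iodide should give the (12Z)-diene under neutral conditions that leave the acetate untouched.

Step 15
Reactants: 25 6,8-bis-O-triethylsilyl ether of the target
Product: 26 target CNP0225877.2
Conditions: HF·pyridine, pyridine/THF, 0 → 25 °C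
Reagents that add atoms: none
Why: fluoride cleavage of both triethylsilyl ethers under buffered, weakly acidic conditions that avoid acetyl migration and spare the diene.

**Compound list**

1 | 2,2,6-trimethylcyclohexan-1-one (racemic) | CC1CCCC(C)(C)C1=O | starting material
2 | allyl chloroformate | C=CCOC(Cl)=O | starting material
3 | lithium 2,6,6-trimethylcyclohex-1-en-1-olate (not isolated) | [Li+].[O-]C1=C(C)CCCC1(C)C | intermediate
4 | allyl 2,6,6-trimethylcyclohex-1-en-1-yl carbonate | C=CCOC(=O)OC1=C(C)CCCC1(C)C | intermediate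
5 | (S)-2-allyl-2,6,6-trimethylcyclohexan-1-one | C=CC[C@]1(C)CCCC(C)(C)C1=O | intermediate
6 | (S)-2,2,6-trimethyl-6-[(E)-prop-1-en-1-yl]cyclohexan-1-one | C/C=C/[C@]1(C)CCCC(C)(C)C1=O | intermediate
7 | (S)-2-[(E)-3-bromoprop-1-en-1-yl]-2,6,6-trimethylcyclohexan-1-one | BrC/C=C/[C@]1(C)CCCC(C)(C)C1=O | intermediate
8 | acetoin (3-hydroxybutan-2-one, racemic) | CC(O)C(C)=O | starting material
9 | 3-{[(2E)-3-[(1S)-1,3,3-trimethyl-2-oxocyclohexyl]prop-2-en-1-yl]oxy}butan-2-one (both epimers at the ether carbon) | CC(=O)C(C)OC/C=C/[C@]1(C)CCCC(C)(C)C1=O | intermediate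
10 | 3-hydroxy-3-methyl-4-[(1S)-1,3,3-trimethyl-2-oxocyclohexyl]hex-5-en-2-one, formed as its potassium alkoxide (not isolated); C8 and C9 as in the target | C=C[C@H]([C@@](C)(O)C(C)=O)[C@]1(C)CCCC(C)(C)C1=O | intermediate
11 | 5,8-dihydroxy-9-vinyl 7-ketone aldol adduct (not isolated; C5 carbinol configuration not defined) | C=C[C@@H]1[C@@](C)(O)C(=O)CC2(O)C(C)(C)CCC[C@]21C | intermediate
12 | 3-hydroxy-3,4a,8,8-tetramethyl-4-vinyl-4,4a,5,6,7,8-hexahydronaphthalen-2(3H)-one; labdane C8–CH3 and C9–vinyl cis, C8–OH trans to the C10 methyl | C=C[C@@H]1[C@@](C)(O)C(=O)C=C2C(C)(C)CCC[C@]21C | intermediate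
13 | dilithium C6=C7 enolate C8 alkoxide of the trans-fused 7-ketone (not isolated) | [Li+].[Li+].C=C[C@@H]1[C@@](C)([O-])C([O-])=C[C@@H]2C(C)(C)CCC[C@]21C | intermediate
14 | trans-fused C6=C7 triethylsilyl enol ether with C8 triethylsilyl ether (H5 trans to the C10 methyl) | C=C[C@@H]1[C@@](C)(O[Si](CC)(CC)CC)C(O[Si](CC)(CC)CC)=C[C@@H]2C(C)(C)CCC[C@]21C | intermediate
15 | 6,7-epoxide of 14 with the oxygen trans to the C10 methyl (not isolated) | C=C[C@@H]1[C@@](C)(O[Si](CC)(CC)CC)[C@@]3(O[Si](CC)(CC)CC)O[C@H]3[C@@H]2C(C)(C)CCC[C@]21C | intermediate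
16 | 6,8-bis(triethylsilyloxy)-9-vinyl 7-ketone; C6–O trans to the C10 methyl | C=C[C@@H]1[C@@](C)(O[Si](CC)(CC)CC)C(=O)[C@@H](O[Si](CC)(CC)CC)[C@@H]2C(C)(C)CCC[C@]21C | intermediate
17 | 6,8-bis(triethylsilyloxy)-9-vinyl 7-alcohol; C7–OH cis to the C10 methyl | C=C[C@@H]1[C@@](C)(O[Si](CC)(CC)CC)[C@H](O)[C@@H](O[Si](CC)(CC)CC)[C@@H]2C(C)(C)CCC[C@]21C | intermediate
18 | 7-acetate of 17 | C=C[C@@H]1[C@@](C)(O[Si](CC)(CC)CC)[C@H](OC(C)=O)[C@@H](O[Si](CC)(CC)CC)[C@@H]2C(C)(C)CCC[C@]21C | intermediate
19 | B-(C12-alkyl)-9-borabicyclo[3.3.1]nonane adduct of 18 (not isolated) | C1CC2CCCC(C1)B2CC[C@@H]1[C@@](C)(O[Si](CC)(CC)CC)[C@H](OC(C)=O)[C@@H](O[Si](CC)(CC)CC)[C@@H]2C(C)(C)CCC[C@]21C | intermediate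
20 | C12 primary alcohol (7-acetate, 6,8-bis-triethylsilyl ether) | OCC[C@@H]1[C@@](C)(O[Si](CC)(CC)CC)[C@H](OC(C)=O)[C@@H](O[Si](CC)(CC)CC)[C@@H]2C(C)(C)CCC[C@]21C | intermediate
21 | C12 aldehyde (7-acetate, 6,8-bis-triethylsilyl ether) | O=CC[C@@H]1[C@@](C)(O[Si](CC)(CC)CC)[C@H](OC(C)=O)[C@@H](O[Si](CC)(CC)CC)[C@@H]2C(C)(C)CCC[C@]21C | intermediate
22 | ethyltriphenylphosphonium iodide | CC[P+](c1ccccc1)(c1ccccc1)c1ccccc1.[I-] | starting material
23 | (12Z)-13-iodo alkene (7-acetate, 6,8-bis-triethylsilyl ether) | I/C(C)=C\C[C@@H]1[C@@](C)(O[Si](CC)(CC)CC)[C@H](OC(C)=O)[C@@H](O[Si](CC)(CC)CC)[C@@H]2C(C)(C)CCC[C@]21C | intermediate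
24 | tributyl(vinyl)stannane | C=C[Sn](CCCC)(CCCC)CCCC | starting material
25 | 6,8-bis-O-triethylsilyl ether of the target | C=C/C(C)=C\C[C@@H]1[C@@](C)(O[Si](CC)(CC)CC)[C@H](OC(C)=O)[C@@H](O[Si](CC)(CC)CC)[C@@H]2C(C)(C)CCC[C@]21C | intermediate
26 | CNP0225877.2: (12Z)-7-acetoxylabda-12,14-diene-6,8-diol of the ent series (10R); 6-OH and 8-OH trans, 7-OAc, 8-CH3 and the C9 side chain cis to the C10 methyl, trans ring fusion | C=C/C(C)=C\C[C@@H]1[C@@](C)(O)[C@H](OC(C)=O)[C@@H](O)[C@@H]2C(C)(C)CCC[C@]21C | target

**Totals and risks**

Total step count: 15. Longest linear sequence: 15 steps (from 1).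

Steps most likely to fail:

1. Step 6. The aldol ring closure onto the C5 carbonyl, which is flanked by two quaternary carbons, may not proceed, so the cascade stops or reverts after the sigmatropic step. Facial selectivity of the rearrangement relative to C10 may also be poor, or a competing [2,3] shift may give another C8/C9 relationship. Fallback, from 6: the lithium acetylide of 2-ethynyl-2-methyl-1,3-dioxolane (n-BuLi, THF, −78 → 0 °C), a small sp nucleophile, is added to the C5 ketone to give the tertiary propargylic alcohol F1. Meyer–Schuster rearrangement (no β-hydrogen, so no competing Rupe pathway) with ketal hydrolysis (Ph3PAuNTf2, monovalent gold, cat., wet MeOH; then aqueous HCl) gives the ene-dione F2, whose alkene isomers equilibrate under acid. An intramolecular carbonyl-ene reaction of the activated C8 ketone with the propenyl group (Me2AlCl, CH2Cl2, −78 °C), a chair-like closure of the citronellal-to-isopulegol kind, forms C8–C9 with the vinyl group and tertiary alcohol and comes back to the route at 12.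

2. Step 7. Reductive loss of the C8 oxygen α to the ketone, over-reduction, or incomplete trapping of the hindered alkoxide and enolate may occur. Fallback, from 12: Luche reduction (NaBH4, CeCl3·7H2O, MeOH, −78 °C; axial hydride) gives the allylic diol F3. Acetylation of its only secondary hydroxyl (Ac2O, pyridine) gives the allylic acetate F4, and Et3SiOTf with 2,6-lutidine gives the C8 silyl ether F5. Hydroboration of both alkenes (BH3·THF; then buffered H2O2), on the ring alkene from the face opposite the axial methyl groups, gives the trans-fused C6,C12-diol F6. Selective oxidation of the primary alcohol (TEMPO cat., PhI(OAc)2) gives the hydroxy aldehyde F7, and silylation of the C6 hydroxyl (Et3SiOTf, 2,6-lutidine) comes back to the route at 21.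

3. Step 4. Allylic bromination may be unselective (bromide at C9 with a transposed alkene, or over-bromination). Fallback, from 6: allylic oxidation of the (E)-methyl group (SeO2 cat., t-BuOOH, CH2Cl2; NaBH4 work-up of any enal) gives the (E)-allylic alcohol F8. O–H insertion of the carbenoid from 3-diazobutan-2-one (Rh2(OAc)4, dirhodium tetraacetate, divalent rhodium, cat., CH2Cl2) then comes back to the route at 9.

Further compounds
F1 | step 6 | 1-[(2-methyl-1,3-dioxolan-2-yl)ethynyl]-2,2,6-trimethyl-6-[(E)-prop-1-en-1-yl]cyclohexan-1-ol (6S; carbinol epimers) | C/C=C/[C@]1(C)CCCC(C)(C)C1(O)C#CC2(C)OCCO2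
F2 | step 6 | 1-{(6S)-2,2,6-trimethyl-6-[(E)-prop-1-en-1-yl]cyclohexylidene}butane-2,3-dione (acyl group on the C10 side) | C/C=C/[C@]1(C)CCCC(C)(C)/C1=C/C(=O)C(C)=O
F3 | step 7 | Δ5-7,8-diol with C9 vinyl (C7–OH cis to the C10 methyl) | C=C[C@@H]1[C@@](C)(O)[C@H](O)C=C2C(C)(C)CCC[C@]21C
F4 | step 7 | 7-acetate of F3 | C=C[C@@H]1[C@@](C)(O)[C@H](OC(C)=O)C=C2C(C)(C)CCC[C@]21C
F5 | step 7 | 8-O-triethylsilyl ether of F4 | C=C[C@@H]1[C@@](C)(O[Si](CC)(CC)CC)[C@H](OC(C)=O)C=C2C(C)(C)CCC[C@]21C
F6 | step 7 | trans-fused C6,C12-diol (7-acetate, 8-triethylsilyl ether) | OCC[C@@H]1[C@@](C)(O[Si](CC)(CC)CC)[C@H](OC(C)=O)[C@@H](O)[C@@H]2C(C)(C)CCC[C@]21C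
F7 | step 7 | 6-hydroxy C12 aldehyde (7-acetate, 8-triethylsilyl ether) | O=CC[C@@H]1[C@@](C)(O[Si](CC)(CC)CC)[C@H](OC(C)=O)[C@@H](O)[C@@H]2C(C)(C)CCC[C@]21C
F8 | step 4 | (S)-2-[(E)-3-hydroxyprop-1-en-1-yl]-2,6,6-trimethylcyclohexan-1-one | OC/C=C/[C@]1(C)CCCC(C)(C)C1=O
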